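Its constants were chosen freely; the run is a simulation.

A small charge of incoming ligand, 69.0 mM against 46 mM of starting complex, was where I began with this flask, since every exchange spends one ligand and turnovers can be counted before any rate is weighed.

starting complex 46 mM (in portions, 3); incoming ligand 69.0 mM; time 40 h; the portions of starting complex follow each other after 1.5 min, the first at the start

    starting complex + incoming ligand → leaving ligand + complex with one exchanged (k1 = 32 /M/min)
    complex with one exchanged + incoming ligand → leaving ligand + complex with two exchanged (k2 = 220 /M/min)
    complex with two exchanged + incoming ligand → leaving ligand + complex with three exchanged (k3 = 9.5 /M/min)
    2 incoming ligand → homo dimer (k4 = 2.5 /M/min)
    crystals ⇌ complex with two exchanged, rate k5*(cs5 - [complex with two exchanged]) while solid is left; crystals form when [complex with two exchanged] > cs5 (cs5 = 22 mM, k5 = 4.7 /min)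

- amounts and yields of complex with two exchanged count crystals too
- two of one species on the left: rate k times its square, two consumed each time
- given per volume of solution although it is solid: crystals
- the reaction counts as stopped when no species that holds the starting complex changes by six tenths of a point or more over the second half of the time
- run time (flask): 40 h

1. which holds at 40 h: what has brought the reaction to rest, or that it has not come to rest (all of the starting complex has reacted / forward and back rates have come level / the incoming ligand has run out first / it is still moving)
2. the complex with two exchanged standing at 40 h, as a percentage of the starting complex charged

I called the exchanges that the charge can pay per starting complex charged the ligand budget 1.50, and I expected the incoming ligand to be the limiting reagent. The second exchange has the larger constant, 220 /M/min against 32 /M/min for the first, so I let the complex with one exchanged pass straight on and solved two extreme versions of the flask. If each reacted complex stopped at two exchanged and paid two turns, the complex with two exchanged would reach a ceiling of 75.0 % of the charge. If each went on to three exchanged and paid 3 turns, 50.0 % would react and none would stand at two exchanged. I took the real flask to lie between these and placed it by the third exchange, whose constant is smaller than the first by the ratio 0.297. So I let that share go on, which makes a reacted complex cost 2.30 turns, so that 65.3 % reacts and 45.9 % stands at two exchanged, with the homo dimer uncounted.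

The forecast said the incoming ligand has run out first and 35 %, within 29 % to 42 %, holding that “the ligand is gone within minutes and roughly half the starting complex is left unreacted”. My figure stood above its range.

The simulation gave the incoming ligand has run out first, with 0 % of it left, and 34.5 %, inside the forecast's range. With the step to the homo dimer struck out, this flask gives 39.8 %. The budget closes: the 54.0 mM of leaving ligand are 1.17 exchanges per starting complex charged, and the 7.50 mM of homo dimer hold the other 0.326, which together make 1.50.

In the neighbour flask with 110 mM of starting complex, the budget is 0.627, so the same reckoning has 27.3 % reacting and 19.2 % at two exchanged. The computed neighbour holds 19.8 % at two exchanged, with 71.9 % of its starting complex unreacted.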